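Take the closed, stirred vessel, hold its temperature, charge starting material and partner, and follow target.

| flask | starting material | partner | time |
|---|---|---|---|
| south-east | 0.200 M | 0.500 M |  |
| south | 0.0800 M | 0.380 M |  |
| north | 0.200 M | 1.00 M |  |
| west | 0.100 M | 0.500 M |  |
| north-west | 0.0400 M | 0.100 M | 16 min |

| run | time / min | [target] / M |
|---|---|---|
| south-east run | 0.57 | 0.0057 |
| south-east run | 1.7 | 0.0180 |
| south-east run | 3.3 | 0.0364 |
| south-east run | 5.3 | 0.0496 |
| south-east run | 7.5 | 0.0641 |
| south-east run | 10 | 0.0796 |
| south-east run | 13 | 0.0837 |
| south-east run | 16 | 0.0881 |
| south run | 0.57 | 0.0017 |
| south run | 1.7 | 0.0097 |
| south run | 3.3 | 0.0151 |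
| south run | 5.3 | 0.0249 |
| south run | 7.5 | 0.0270 |
| south run | 10 | 0.0334 |
| south run | 13 | 0.0305 |
| south run | 16 | 0.0264 |
| north run | 0.57 | 0.0094 |
| north run | 1.7 | 0.0417 |
| north run | 3.3 | 0.0661 |
| north run | 5.3 | 0.0902 |
| north run | 7.5 | 0.1129 |
| north run | 10 | 0.1203 |
| north run | 13 | 0.1221 |
| north run | 16 | 0.1222 |
| west run | 0.57 | 0.0017 |
| west run | 1.7 | 0.0119 |
| west run | 3.3 | 0.0228 |
| west run | 5.3 | 0.0308 |
| west run | 7.5 | 0.0422 |
| west run | 10 | 0.0394 |
| west run | 13 | 0.0432 |
| west run | 16 | 0.0452 |

(standard deviation of a reading: 0.002 M)

- Overall: starting material + partner -> target.
- Constant volume, constant temperature.
- A reading of a species includes what of it is bound.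
- "The second partner" is partner.
- An order is taken over about fifteen percent of the charge, up and down.

- how the opening rate goes with [partner] round the charge of the south-east run: the exponent of the rate at two percent of starting material gone to target
- how the opening rate goes with [starting material] round the charge of the south-east run: the exponent of the rate at two percent of starting material gone to target (one fixed amount of target, the same in the runs compared)
- target in the north-west run at 16 min, as a share of the starting material charged

Read the opening first. Add the readings at 1.7 min and 3.3 min in each run. The north run, with twice the partner of the south-east run, gives a partner exponent of 0.987. The south-east run, with twice the starting material of the west run, gives 0.649. Both span a doubling, wider than the margin asked, and both carry the scatter.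

Now read the ends as shares of the starting material charged. At 16 min the south-east run stands at 44.0% and the west run at 45.2%, on equal partner. The north run, with more partner, stands higher at 61.1%. In these runs, then, the share moves with partner and stays put with the charge of starting material.

Take the mean partner of the north run, 0.939 M, halfway between charge and end. Multiply it by the unturned share over the turned share to get 0.598 M: the split concentration, the partner level at which half of the starting material ends as target. The share, or selectivity, is then mean partner over mean partner plus split concentration. Try it on the south-east run: mean partner 0.456 M gives 43.3%.

For the north-west run my mean partner is 0.0971 M, so I reckon 14.0% at 16 min. That figure takes the north-west run as finished by 16 min, and this is my assumption, not a reading of that flask.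

The forecast gives 1.03 for partner, 0.52 for starting material and 13.2% for the north-west share, holding that “this looks like a reversible reaction”. Its share lies 0.80 percentage points below mine.

The flask gives 1.0 for partner, 0.59 for starting material and 14.4% for the north-west share, so the forecast stands on all of them.

    starting material + partner → target + by-product (0.5550 M⁻¹ min⁻¹)
    starting material → decomposed substrate (0.3144 min⁻¹)
    2 starting material ⇌ idle substrate dimer, settled at all times (35.80 M⁻¹)

In the north-west run the free starting material, 44.2% of the charge at the start with the rest held as idle substrate dimer, fed both steps at once, the step to decomposed substrate running 5.66 times the step to target at the partner charged. The scheme holds no return from target, and target reached 14.4% at 16 min against the 14.0% reckoned from 0.598 M. In the south run the same split concentration gives 37.9%, and its readings at 10 min, 13 min and 16 min average 37.6% of its charge.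

The earlier runs and the new flask were computed for an exercise; the scatter is artificial.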